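## Retrosynthetic overview
1. The C13 enone and the butenolide come last. Both arise from a ten-membered cross-conjugated dienone ester by ring A allylic oxidation, ketone reduction with lactonisation, and re-oxidation at C13.
2. The ten-membered carbocycle comes from a ring expansion. A C8 vinylmagnesium attacks C7 of a seven-membered O2–C7 enoate lactone; the freed O2 is tigloylated in the same flask.
3. The lactone comes from a C2 ketone (CBS reduction sets C2). The ketone comes from the ring A aldehyde and a C3–C7 zinc reagent whose Z alkene is taken from a pyranone.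
4. Ring A (C1, C10, C14) comes from an enantioselective Diels–Alder reaction of a dienyl acetate with an (E)-enal that carries the (Z)-β-iodoenoate arm.
5. Ring order: ring A, then the seven-membered lactone, then the ten-membered ring, then the butenolide.

Assumption: briarane numbering is used throughout (C1 quaternary, C2 tiglate carbinol, C5=C6, C7 lactone carbinol, C8=C17, C10 ring-fusion CH, C11–C14 ring A, C19 lactone C=O); the sense of induction in step 5 follows the usual formyl C–H···O model, and the antipodal catalyst would be used if 10 came out as its mirror image.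

## Route

Step 1
Reactants: 1 pent-3-yn-1-ol
Product: 3 (Z)-5-hydroxy-3-iodo-2-methylpent-2-enoic acid, via vinyltitanium carboxylate 2 (not isolated)
Conditions: iPrMgCl (3.4 equiv), Ti(OiPr)4 (1.2 equiv), Et2O, −78 to −40 °C; CO2 (1 atm), −40 °C; I2, −78 to 0 °C; 1 M HCl
Reagents that add atoms: carbon dioxide O=C=O; iodine [I][I]
Why: Sato-type alkyne–titanium chemistry, in which the tethered alkoxide holds the divalent-titanium alkyne complex so that CO2 inserts into the distal Ti–C bond (C17) and iodinolysis cleaves the chelated proximal Ti–C8 bond, a net syn addition that places I and CO2H cis (Z).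

Step 2
Reactants: 3 (Z)-5-hydroxy-3-iodo-2-methylpent-2-enoic acid
Product: 4 methyl (Z)-5-hydroxy-3-iodo-2-methylpent-2-enoate
Conditions: MeI, KHCO3, DMF, rt
Reagents that add atoms: iodomethane C[I]
Why: SN2 O-alkylation of the carboxylate, which leaves the alcohol and the alkene geometry untouched.

Step 3
Reactants: 4 methyl (Z)-5-hydroxy-3-iodo-2-methylpent-2-enoate
Product: 6 methyl (2Z,5E)-3-iodo-2,6-dimethyl-7-oxohepta-2,5-dienoate, via iodo aldehyde 5 (not isolated)
Conditions: Dess–Martin periodinane, CH2Cl2, 0 °C; then Ph3P=C(Me)CHO (2 equiv), rt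
Reagents that add atoms: 2-(triphenyl-λ5-phosphanylidene)propanal CC(C=O)=P(c1ccccc1)(c1ccccc1)c1ccccc1
Why: Dess–Martin oxidation followed in the same flask by a Wittig olefination with a stabilised ylide, which traps the sensitive β,γ-unsaturated aldehyde at once and gives the (E)-2-methylenal.

Step 4
Reactants: 7 (E)-pent-2-enal; 8 acetic anhydride
Product: 9 (1E,3E)-penta-1,3-dien-1-yl acetate
Conditions: Et3N, DMAP (cat.), 60 °C; (1E,3E) isomer by distillation
Reagents that add atoms: none
Why: O-acylation of the extended enolate (dienol acetate formation); any 1Z isomer left is inert in step 5.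

Step 5
Reactants: 6 methyl (2Z,5E)-3-iodo-2,6-dimethyl-7-oxohepta-2,5-dienoate; 9 (1E,3E)-penta-1,3-dien-1-yl acetate
Product: 10 (1R,4S,5R,6S)-6-formyl-5-[(Z)-2-iodo-4-methoxy-3-methyl-4-oxobut-2-enyl]-4,6-dimethylcyclohex-2-en-1-yl acetate
Conditions: B-(o-tolyl)oxazaborolidine from (S)-diphenylprolinol (20 mol%), Tf2NH (18 mol%), CH2Cl2, −78 to −40 °C
Reagents that add atoms: none
Why: Catalytic enantioselective Diels–Alder reaction in which only the formyl-activated alkene reacts, the acetoxy terminus bonds to the formyl-bearing carbon (ortho rule), the E-enal fixes Me-15 cis to C9 (C1/C10), the endo-formyl transition state puts OAc cis to CHO (C14), and the shielded face of the bound enal sets the absolute configuration.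

Step 6
Reactants: 11 4-methyl-5,6-dihydro-2H-pyran-2-one
Product: 13 methyl (Z)-5-iodo-3-methylpent-2-enoate, via silyl ester 12 (not isolated)
Conditions: Me3SiI, CH2Cl2, 0 °C to rt; then MeOH, rt
Reagents that add atoms: iodotrimethylsilane C[Si](C)(C)[I]; methanol CO
Why: Silyl-activated SN2 opening of the lactone at O–CH2 followed by acid-catalysed esterification, which carries the ring-locked Z alkene (later C5=C6) into the open chain.

Step 7
Reactants: 13 methyl (Z)-5-iodo-3-methylpent-2-enoate; 10 ring A aldehyde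
Product: 15 C2 carbinol (C2 epimer mixture; CHO of 10 turned into CH(OH)CH2CH2C(Me)=CHCO2Me), via alkylzinc iodide 14 (not isolated)
Conditions: 13, Zn, LiCl, THF, 40 °C; then MgCl2, 10, THF, 25 °C
Reagents that add atoms: none
Why: Zinc insertion into the primary iodide gives an ester-tolerant alkylzinc whose MgCl2-accelerated 1,2-addition is selective for the aldehyde, and the C2 ratio does not matter because step 8 removes this centre.

Step 8
Reactants: 15 C2 carbinol
Product: 16 C2 ketone (ring A stereocentres as in 10)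
Conditions: Dess–Martin periodinane, CH2Cl2, 0 °C to rt
Reagents that add atoms: none
Why: Dess–Martin oxidation of the only hydroxyl under neutral conditions, which spares the acetate, both enoates and the vinyl iodide.

Step 9
Reactants: 16 C2 ketone
Product: 18 seven-membered lactone ((7S)-7-substituted 4-methyl-6,7-dihydrooxepin-2(5H)-one; C2 is S), via (2S)-hydroxy diester 17 (not isolated)
Conditions: (R)-Me-CBS (20 mol%), BH3·SMe2, THF, −20 °C; MeOH; then CSA (20 mol%), PhMe, 5 Å MS, 90 °C
Reagents that add atoms: none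
Why: Corey–Bakshi–Shibata reduction tells the tertiary-alkyl side (C1) from the primary-alkyl side (C3), so the (R)-catalyst gives (2S), and acid-catalysed transesterification onto the cis-disposed (Z)-enoate closes the lactone as methanol is removed.

Step 10
Reactants: 18 seven-membered lactone; 19 (E)-2-methylbut-2-enoyl chloride
Product: 23 ten-membered (5Z,8Z)-dienone ester 2-tiglate, via vinylmagnesium chloride 20 (not isolated), via bridged hemiketal alkoxide 21 (not isolated), via ring-expanded alkoxide 22 (not isolated)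
Conditions: iPrMgCl·LiCl (1.1 equiv), THF (0.005 M), −40 to 0 °C; then 19 (2 equiv), DMAP (cat.), 0 °C to rt
Reagents that add atoms: none
Why: Proposed new method: iodine–magnesium exchange gives the configurationally stable, ester-chelated (Z)-β-magnesiated enoate 20, whose C8 carbanion on the equatorial C10 arm lies gauche to the equatorial C1 arm and reaches the lactone carbonyl C7 through a seven-membered transition state (the axial acetate is trans-1,3 and out of reach), and the bridged hemiketal alkoxide 21 then collapses by expelling the C2 alkoxide, which converts the seven-membered lactone into the ten-membered carbocycle (driven by the change from C-anion to O-anion and by the cross-conjugated dienone), forms C7–C8, keeps C2 and both alkene geometries, and lets O2 be acylated in the same flask; the closest known reaction types are intramolecular nucleophilic acyl substitution of halo esters (SmI2- or titanium-mediated) and the addition of magnesiated enoates to aldehydes, neither shown for a lactone-to-carbocycle expansion to a ten-membered ring.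

Step 11
Reactants: 23 ten-membered dienone ester 2-tiglate
Product: 24 C13 enone of 23 (ring A: C11(Me)=C12–C13=O)
Conditions: Rh2(cap)4 (1 mol%), 70% aq. tBuOOH (5 equiv), ClCH2CH2Cl, 40 °C
Reagents that add atoms: tert-butyl hydroperoxide CC(C)(C)OO
Why: Dirhodium-caprolactamate allylic oxidation (tert-butylperoxyl radical chain) in which C12=C13 is the only electron-rich alkene left, so the tertiary allylic C11–H is abstracted, the allyl radical is trapped at the less hindered C13, and the mixed peroxide collapses to the transposed enone with loss of the C11 stereocentre.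

Step 12
Reactants: 24 C13 enone
Product: 26 (7R)-butenolide with C13 allylic alcohol (C13 epimers), via diol ester 25 (not isolated)
Conditions: (S)-Me-CBS (30 mol%), BH3·SMe2 (2.2 equiv), THF, −30 °C; MeOH; SiO2
Reagents that add atoms: none
Why: CBS reduction with the tetrasubstituted alkenyl C8 as large group and C6 as small group gives (7R) with the (S)-catalyst, which matches outer-face attack on the dienone in the conformation inherited from 21, after which the C7 hydroxyl lactonises onto the cis ester and the co-reduced C13 ketone is restored in step 13.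

Step 13
Reactants: 26 butenolide allylic alcohol
Product: 27 target (1R,2S,5Z,7R,10R,14S)
Conditions: Dess–Martin periodinane, CH2Cl2, 0 °C to rt
Reagents that add atoms: none
Why: Dess–Martin oxidation of the only free (allylic) hydroxyl restores the C13 enone under neutral conditions that do not epimerise C14, C10 or C7.

## Compound list
1 | pent-3-yn-1-ol | CC#CCCO | starting material
2 | vinyltitanium carboxylate (Ti bound to C8, chain alkoxide O, carboxylate O and one OiPr) | CC1=C2CCO[Ti]2(OC(C)C)OC1=O | intermediate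
3 | (Z)-5-hydroxy-3-iodo-2-methylpent-2-enoic acid | OCC/C([I])=C(\C)C(=O)O | intermediate
4 | methyl (Z)-5-hydroxy-3-iodo-2-methylpent-2-enoate | OCC/C([I])=C(\C)C(=O)OC | intermediate
5 | methyl (Z)-3-iodo-2-methyl-5-oxopent-2-enoate | O=CC/C([I])=C(\C)C(=O)OC | intermediate
6 | methyl (2Z,5E)-3-iodo-2,6-dimethyl-7-oxohepta-2,5-dienoate | O=C/C(C)=C/C/C([I])=C(\C)C(=O)OC | intermediate
7 | (E)-pent-2-enal | CC/C=C/C=O | starting material
8 | acetic anhydride | CC(=O)OC(C)=O | starting material
9 | (1E,3E)-penta-1,3-dien-1-yl acetate | C/C=C/C=C/OC(C)=O | intermediate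
10 | (1R,4S,5R,6S)-6-formyl-5-[(Z)-2-iodo-4-methoxy-3-methyl-4-oxobut-2-enyl]-4,6-dimethylcyclohex-2-en-1-yl acetate | O=C[C@]1(C)[C@H](OC(C)=O)C=C[C@H](C)[C@H]1C/C([I])=C(\C)C(=O)OC | intermediate
11 | 4-methyl-5,6-dihydro-2H-pyran-2-one | CC1=CC(=O)OCC1 | starting material
12 | trimethylsilyl (Z)-5-iodo-3-methylpent-2-enoate | C[Si](C)(C)OC(=O)\C=C(C)/CC[I] | intermediate
13 | methyl (Z)-5-iodo-3-methylpent-2-enoate | COC(=O)\C=C(C)/CC[I] | intermediate
14 | [(Z)-5-methoxy-3-methyl-5-oxopent-3-enyl]zinc iodide | COC(=O)\C=C(C)/CC[Zn][I] | intermediate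
15 | C2 carbinol, C2 epimer mixture | COC(=O)\C=C(C)/CCC(O)[C@]1(C)[C@H](OC(C)=O)C=C[C@H](C)[C@H]1C/C([I])=C(\C)C(=O)OC | intermediate
16 | C2 ketone | COC(=O)\C=C(C)/CCC(=O)[C@]1(C)[C@H](OC(C)=O)C=C[C@H](C)[C@H]1C/C([I])=C(\C)C(=O)OC | intermediate
17 | (2S)-hydroxy diester | COC(=O)\C=C(C)/CC[C@H](O)[C@]1(C)[C@H](OC(C)=O)C=C[C@H](C)[C@H]1C/C([I])=C(\C)C(=O)OC | intermediate
18 | seven-membered O2–C7 enoate lactone, (2S) | CC1=CC(=O)O[C@@H](CC1)[C@]2(C)[C@H](OC(C)=O)C=C[C@H](C)[C@H]2C/C([I])=C(\C)C(=O)OC | intermediate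
19 | (E)-2-methylbut-2-enoyl chloride (tigloyl chloride) | C/C=C(\C)C(=O)Cl | starting material
20 | C8 vinylmagnesium chloride of 18 | CC1=CC(=O)O[C@@H](CC1)[C@]2(C)[C@H](OC(C)=O)C=C[C@H](C)[C@H]2C/C([Mg]Cl)=C(\C)C(=O)OC | intermediate
21 | O2-bridged hemiketal magnesium alkoxide (C7 tetrahedral) | Cl[Mg]O[C@]12C=C(C)CC[C@H](O1)[C@]3(C)[C@H](OC(C)=O)C=C[C@H](C)[C@H]3C/C2=C(\C)C(=O)OC | intermediate
22 | ring-expanded C2 magnesium alkoxide | Cl[Mg]O[C@H]1CC/C(C)=C\C(=O)/C(=C(/C)C(=O)OC)C[C@@H]2[C@@H](C)C=C[C@@H](OC(C)=O)[C@@]12C | intermediate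
23 | ten-membered (5Z,8Z)-dienone methyl ester, 2-tiglate, 14-acetate, ring A alkene | C/C=C(\C)C(=O)O[C@H]1CC/C(C)=C\C(=O)/C(=C(/C)C(=O)OC)C[C@@H]2[C@@H](C)C=C[C@@H](OC(C)=O)[C@@]12C | intermediate
24 | C13 enone of 23 | C/C=C(\C)C(=O)O[C@H]1CC/C(C)=C\C(=O)/C(=C(/C)C(=O)OC)C[C@@H]2C(C)=CC(=O)[C@@H](OC(C)=O)[C@@]12C | intermediate
25 | (7R)-C7,C13-diol ester, C13 epimers | C/C=C(\C)C(=O)O[C@H]1CC/C(C)=C\[C@@H](O)/C(=C(/C)C(=O)OC)C[C@@H]2C(C)=CC(O)[C@@H](OC(C)=O)[C@@]12C | intermediate
26 | (7R)-butenolide, C13 allylic alcohol, C13 epimers | C/C=C(\C)C(=O)O[C@H]1CC/C(C)=C\[C@H]2OC(=O)C(C)=C2C[C@@H]2C(C)=CC(O)[C@@H](OC(C)=O)[C@@]12C | intermediate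
27 | CNP0218548.3 | C/C=C(\C)C(=O)O[C@H]1CC/C(C)=C\[C@H]2OC(=O)C(C)=C2C[C@@H]2C(C)=CC(=O)[C@@H](OC(C)=O)[C@@]12C | target

## Step count and weak points
Total steps: 13. Longest linear sequence: 11 (steps 1, 2, 3, 5, 7, 8, 9, 10, 11, 12, 13).

**Step 10 (new ring expansion).**
- Risk: the chelated vinylmagnesium may be too weak a nucleophile for the conjugated lactone, or 21 may not open.
- Fallback (known chemistry): sets out from 18 and comes back at 23.
- Me2AlN(OMe)Me (from AlMe3 and MeNH(OMe)·HCl, 1.1 equiv, CH2Cl2, 0 °C) opens the lactone to the (2S)-hydroxy Weinreb amide F4. The neopentyl axial acetate and the tetrasubstituted ester react more slowly.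
- 19 with DMAP gives the tiglate Weinreb amide F5.
- Iodine–magnesium exchange (iPrMgCl·LiCl, −40 °C, slow addition, high dilution) then closes C7–C8 directly by a Weinreb ketone synthesis. The chelated adduct releases 23 on work-up.

**Step 5 (Diels–Alder).**
- Risk: a trisubstituted enal and a 1,4-disubstituted acyloxydiene may react too slowly, or 9 may not survive the strong acid.
- Fallback: sets out from 7 (with 6) and comes back at 10.
- TBSOTf/Et3N converts 7 into the much more electron-rich (1E,3E)-1-(tert-butyldimethylsilyloxy)penta-1,3-diene F1.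
- F1 cycloadds to 6 at −78 °C with the same ortho/endo sense to give the silyl ether aldehyde F2.
- HF·pyridine frees the C14 alcohol F3, and Ac2O/pyridine gives 10.

**Step 11 (allylic oxidation).**
- Risk: trapping at C11 (a dead-end tertiary peroxide) or attack at C4 or C9.
- Fallback: sets out from 23 and comes back at 26.
- A Schenck ene reaction (O2, tetraphenylporphyrin, hν, CH2Cl2, 0 °C) uses the pseudoaxial β C11–H and gives the 13β-hydroperoxide F6 with C11=C12.
- PPh3 reduces F6 to the allylic alcohol F7.
- The conditions of step 12 then only have to reduce C7. They give 26 as a single C13 epimer, which step 13 oxidises as before.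

## Further compounds
F1 | step 5 | (1E,3E)-1-(tert-butyldimethylsilyloxy)penta-1,3-diene | C/C=C/C=C/O[Si](C)(C)C(C)(C)C
F2 | step 5 | 14-O-TBS analogue of 10 | O=C[C@]1(C)[C@H](O[Si](C)(C)C(C)(C)C)C=C[C@H](C)[C@H]1C/C([I])=C(\C)C(=O)OC
F3 | step 5 | 14-hydroxy analogue of 10 | O=C[C@]1(C)[C@H](O)C=C[C@H](C)[C@H]1C/C([I])=C(\C)C(=O)OC
F4 | step 10 | (2S)-hydroxy (Z)-enoic Weinreb amide | CON(C)C(=O)\C=C(C)/CC[C@H](O)[C@]1(C)[C@H](OC(C)=O)C=C[C@H](C)[C@H]1C/C([I])=C(\C)C(=O)OC
F5 | step 10 | 2-tiglate of F4 | CON(C)C(=O)\C=C(C)/CC[C@H](OC(=O)/C(C)=C/C)[C@]1(C)[C@H](OC(C)=O)C=C[C@H](C)[C@H]1C/C([I])=C(\C)C(=O)OC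
F6 | step 11 | 13β-hydroperoxide, C11=C12, C7 ketone | C/C=C(\C)C(=O)O[C@H]1CC/C(C)=C\C(=O)/C(=C(/C)C(=O)OC)C[C@@H]2C(C)=C[C@H](OO)[C@@H](OC(C)=O)[C@@]12C
F7 | step 11 | 13β-alcohol, C11=C12, C7 ketone | C/C=C(\C)C(=O)O[C@H]1CC/C(C)=C\C(=O)/C(=C(/C)C(=O)OC)C[C@@H]2C(C)=C[C@H](O)[C@@H](OC(C)=O)[C@@]12C
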